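The ratio of the Z charged to the rate per litre at which Z appears as X gives the time the charge can last at that rate.

in all of them: G 0.121 M

| charge | Z | remark | time |
|---|---|---|---|
| noon | 0.062 M | run made earlier |  |
| spring | 0.14 M | run made earlier |  |
| flask | 0.093 M |  | 20 min |

| run | time / min | X / % | L / % |
|---|---|---|---|
| noon | 1.33 | 6.4 | 7.0 |
| noon | 3.00 | 17.7 | 15.8 |
| noon | 6.00 | 35.3 | 32.7 |
| noon | 15.0 | 87.4 | 85.9 |
| spring | 4.00 | 11.0 | 9.0 |
| spring | 8.00 | 20.9 | 19.4 |
| spring | 12.0 | 30.5 | 28.7 |
| spring | 15.0 | 38.8 | 37.7 |

(scatter of a reading: 0.5 percentage points)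

- amounts and yields of X count L too
- given per volume of solution although it is solid: Z, L
- what was read earlier has a scatter of 0.5 percentage points, one standard deviation
- at the start none of Z is in solution
- D is what Z becomes in solution
- D means what is dissolved; the solid is not counted in it

- X and L together at 20 min, in percent of the Z charged
- concentration of D in solution at 20 min, in percent of saturation

Averaged up to 15.0 min, the readings of the noon run give X made at 0.00361 M min⁻¹ and those of the spring run at 0.00362 M min⁻¹, which agree although the Z charges differ, so the readings show a feed of zero order in the Z charged. The flask's charge over this feed is its emptying time, 25.7 min. For the flask to stand finished at 20 min, the emptying time would have to be no longer than that; it is longer by 5.70 min. This reckoning therefore expects solid Z to remain and gives 77.9% for X and L together, slightly above the forecast. The readings hold no c(D).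

The forecast gives 77.5% and 100%, on the ground that “solid persists and D stays saturated”.

The flask gives 76.0%, with c(D) at 1.47% of saturation; at 9.97 min its D has a half-life of 0.066 min by the step with G, short against the run.

    G ⇌ J (K = 2.40, k = 0.0140 s⁻¹)
    X ⇌ E (K = 0.350, k = 4.60 × 10⁻⁴ s⁻¹)
    Z ⇌ D, rate k3*(cs3 - [D]) while solid is left; crystals form when [D] > cs3 (solubility = 44.0 mM, k = 0.00150 s⁻¹)
    D + X → Q (k = 7.00 M⁻¹ s⁻¹)
    L ⇌ X, rate k5*(cs5 - [X]) while solid is left; crystals form when [X] > cs5 (solubility = 0.960 mM, k = 0.370 s⁻¹)
    D + G → X (k = 7.90 M⁻¹ s⁻¹)

At 20.0 min the flask has not come to rest: Z stands at 15.6% of its charge and Q at 7.42%. The neighbour read at 50 min, beyond the emptying time, holds Z at 0% and gives 89.2%. Left for 200 min, the flask gains 13 percentage points and reaches 89.2%.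

The data were generated by integration on assumed constants, and the scatter is random.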